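- The constants of this flask were hidden from me, so I began from the charges and the two runs already made.

the same everywhere: free catalyst 16 mM

| charge | starting material | coupling partner | protic impurity | remark |
|---|---|---|---|---|
| ochre | 0.45 M | 1.6 M | 0.096 M | run made earlier |
| violet | 0.70 M | 1.6 M | 0.096 M | run made earlier |
| flask | 0.32 M | 1.60 M | 0.0960 M |  |

| run | time / min | product / % | starting material / % |
|---|---|---|---|
| ochre | 20.0 | 15.6 | 61.2 |
| ochre | 40.0 | 31.2 | 45.2 |
| ochre | 50.0 | 38.0 | 38.7 |
| ochre | 80.0 | 56.1 | 21.4 |
| ochre | 90.0 | 61.3 | 16.3 |
| ochre | 120 | 71.9 | 7.3 |
| violet | 8.00 | 4.1 | 81.7 |
| violet | 15.0 | 8.6 | 76.3 |
| violet | 25.0 | 14.3 | 70.5 |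
| violet | 40.0 | 23.3 | 60.5 |
| violet | 60.0 | 34.6 | 49.7 |
| violet | 120 | 64.2 | 20.9 |

(readings scatter by 0.3 percentage points)

- no earlier run changes the charge of free catalyst; that part of a forecast is a guess
- no earlier run changes the charge of coupling partner; that part of a forecast is a guess

- apparent order in free catalyst when 10% of the starting material are converted (percent change of the rate of making product for one percent more free catalyst charged)
- factor on the rate of making product when 10% of the starting material are converted if coupling partner is charged twice over

- Ochre is the neighbour: it had the same [protic impurity] and [free catalyst] as the flask, but more [starting material]. At 120 min, 20.8% of the ochre charge read as neither product nor starting material.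
- I therefore carried one quantity: charged [protic impurity] over charged [starting material], which is 30.0% for the flask. I called it the impurity share, the part of the charge I took to be lost one for one to the impurity.
- For ochre the impurity share is 21.3%, close to that reading. By charge, the protic impurity is the limiting reagent of this loss, with 0.0960 M against 0.32 M of starting material in the flask.
- The same impurity on a smaller charge takes a larger part, more in the flask than in ochre. So I put the flask's final product at 70.0%, lower than the 78.7% I put for ochre.
- In the flask, the mark of 10% conversion is 32.0 mM of starting material, less than the 96 mM of protic impurity. The mark therefore lay inside the early loss, and I doubted a plain order of one there, though no run had changed [free catalyst].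
- The forecast gave 0.97 for the order and 1.15 for the factor, calling the first about one, “less a small reservoir correction from bound starting material”. My doubt pointed lower.
- The flask gave an order of 0.60 and a factor of 1.02, so the forecast's factor held within its tolerance and its order stood too high.

    starting material + protic impurity → quenched substrate (k = 0.00740 /M/s)
    starting material + free catalyst → catalyst intermediate A (k = 0.0450 /M/s)
    catalyst intermediate A ⇌ catalyst intermediate B (K = 1.50, k = 0.0230 /s)
    coupling partner + catalyst intermediate B → catalyst intermediate C (k = 0.230 /M/s)
    catalyst intermediate C → free catalyst + product (k = 0.00720 /s)

- The two parted on the order. In the run with the reaction of starting material and protic impurity taken away, the order was 1.0 instead of 0.60. At the start, the flask's starting material went to free catalyst and to protic impurity at a rate ratio of 1.0. At 15.0 h the flask held 70.3% product and 29.7% quenched substrate, against my 70.0% for product. For violet the impurity share is 13.7%, which leaves 86.3% for product and starting material together, and at 120 min its product plus starting material read 85.1%.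

The earlier runs and the new flask were computed with made-up constants; noise was put on by code.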